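**Numbering used throughout.** 1 (Z)-but-2-ene-1,4-diol; 2 its mono-PMB ether; 3 epoxy alcohol; 4 diol; 5 primary tosylate (not isolated); 6 epoxide; 7 4-iodobenzaldehyde; 8 its dioxolane; 9 annulation product; 10 aldehyde; 11 hydroxy aldehyde; 12 p-coumaric acid; 13 bis-silyl compound (not isolated); 14 silyl-protected acid; 15 silylated ester; 16 phenolic ester aldehyde; 17 malonic acid; 18 target. Atom labels: O1, C2, C3, C3a, C4–C7, C7a for the dihydrobenzofuran; C1' is the methyl-bearing side-chain carbon and C2' its CH2O carbon. PMB = 4-methoxybenzyl, TBS = tert-butyldimethylsilyl.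

## Analysis of the target

Target 18 is a 2,3-dihydrobenzofuran: a benzene ring (C3a, C4–C7, C7a) fused to the five-membered ring O1–C2–C3–C3a–C7a. C5 carries an (E)-acrylic acid, and C2 carries a propan-2-yl side chain whose C2' oxygen is acylated by (E)-4-hydroxycinnamic acid. There are two adjacent stereocentres, C2 in the ring and C1' just outside it, both S; in the zigzag C3–C2–C1'–C2' the ring oxygen O1 and the methyl group lie on the same side (syn). C1' is exocyclic and carries only small groups, so the ring cannot be trusted to control it, and the pair is best built as an acyclic unit by stereospecific reactions. The molecule holds two cinnamate-type E-alkenes, a free phenol, and a free carboxylic acid beside a carboxylic ester, so the acid cannot be released by a late saponification. The electron-rich dihydrobenzofuran can be dehydrogenated to a benzofuran, which argues for an electron-withdrawing group on C5 whenever an oxidant is used. The plan rests on one feature: C3a and C7a are ortho neighbours and C7a is para to C5. The unit O1–C2–C3 with C1' and both stereocentres is therefore a terminal epoxide, C7a is the iodine-bearing carbon of a para-substituted iodoarene, and C3a is one of its two equivalent ortho C–H positions.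

## Retrosynthetic reasoning

**18 to 16 and 17.** The Cα=Cβ bond of the acrylic acid on C5 is cut, giving aldehyde 16 and malonic acid 17. Cutting here gives the free E-acid directly from a decarboxylative condensation; any acrylate ester would need a final ester cleavage beside the coumarate ester. The forward reaction must condense and decarboxylate without touching the ester or the phenol.

**16 to 11 and 14.** The ester bond between the C2' oxygen and the coumaroyl carbonyl is cut. A free phenol would compete as acyl acceptor, so the acid is used as silyl ether 14 (from 12 through 13). The ester is first obtained as 15 and then desilylated to 16.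

**11 to 10 to 9.** Alcohol 11 comes from PMB ether 10 by oxidative debenzylation, and 10 from acetal 9 by hydrolysis. The acetal is opened first so that the oxidant meets an arene deactivated by the formyl group.

**9 to 8 and 6 (key disconnection).** Bonds C3–C3a and O1–C7a are cut together. They sit on adjacent aromatic carbons, so one operation removes the whole heterocycle and places both stereocentres in a small acyclic fragment. Cutting O1–C2 or C2–C3 instead would force C2 to be created during ring closure next to C1'. The forward reaction must alkylate one ortho C–H of iodide 8 with the CH2 terminus of epoxide 6, join the liberated oxygen to the ipso carbon, and do so only once.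

**6 to 4.** The oxirane O–CH2 bond is cut, giving diol 4; the forward closure runs through primary tosylate 5 and leaves the C2–O bond untouched.

**4 to 3.** The C1'–CH3 bond is cut, giving cis-epoxy alcohol 3. Methyl transfer with inversion at the carbon remote from the free hydroxyl turns the cis-epoxide into the syn O/CH3 arrangement that 18 needs.

**3 to 2 to 1.** The epoxide oxygen is removed to Z-allylic alcohol 2 (Katsuki–Sharpless epoxidation sets the absolute configuration), and 2 is the mono-ether of symmetrical diol 1.

**8 to 7.** The acetal is cut back to 4-iodobenzaldehyde 7; the mask is needed because the annulation generates an alkoxide in hot carbonate.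

## Alternatives that were turned down

**Alternative 1:** The disconnection is C3–C3a plus O1–C2, leading to 4-bromo-2-iodophenol A1 and the silyloxymethyl-substituted butadiene A2. In the forward step zerovalent palladium (Pd2(dba)3 with a chiral phosphine) inserts into the C–I bond of A1, the aryl group adds to the unsubstituted vinyl terminus of A2, and the phenoxide captures the π-allyl at the internal carbon. This gives the 2-alkenyl dihydrobenzofuran A3 with C2 set by the ligand.
- For: the partners are achiral and simple, the stereocontrol is catalytic, and the bromide allows the acrylate to be attached by a Heck reaction. On endgame step economy it is stronger than the chosen route.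
- Against: only C2 is set. C1' must then be made by hydrogenating the 1,1-disubstituted alkene of A3 under acyclic 1,2-induction from C2, with no strong directing group and an aryl bromide present.
- Comparison: the chosen route fixes both centres before the fragments meet and creates none in the key step; it pays with more protecting-group steps.

**Alternative 2:** The disconnection is O1–C2 plus C1'–C2', leading to the (E)-ortho-crotylphenol A4. In the forward step PdCl2(MeCN)2, a chiral bisoxazoline, CuCl2, carbon monoxide and methanol effect anti attack of the phenol on the palladium-bound alkene at C2 (5-exo-trig), then CO insertion at C1'. This gives ester A5 with both stereocentres.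
- For: it creates the whole stereodiad in one catalytic step from an achiral phenol, which is more elegant than the chosen route.
- Against: the secondary alkylpalladium at C1' has β-hydrogens on CH3 and on C2, so β-hydride elimination competes with CO insertion. Syn and anti oxypalladation can both operate, so the relative configuration is not secure. Enantiocontrol is weakest for 1,2-disubstituted alkenes, and the centre next to the ester in A5 can epimerise before reduction to C2'.
- Comparison: the chosen route uses stoichiometric, stereospecific steps of known sense instead, at the cost of a longer fragment synthesis.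

**Alternative 3:** The disconnection is C2–C3, leading to tosylhydrazone A6, whose side chain comes from the chiral pool. In the forward step base releases the aryldiazomethane, and cobalt tetraphenylporphyrin Co(TPP) (divalent cobalt) or a chiral amidoporphyrin analogue forms a carbene radical. This abstracts the 1,5-hydrogen of the OCH2 group and closes C2–C3, giving A7.
- For: assembly is by simple O-alkylation, C1' is enantiopure from the start, the site of C–H abstraction is unambiguous, and there is no mono- versus di-alkylation problem. It is probably the shortest route.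
- Against: C2 is created through a planar radical next to C1', so the diastereomer ratio depends on the catalyst overriding a weak substrate bias. High selectivity of this reaction type is tied to aryl- or acceptor-stabilised cases.
- Comparison: the chosen key step is stereochemically silent; its own risk is mono-selectivity, which is a yield question, not a stereochemical one.

Key step: step 6

Assumption: the bridgehead-substituted norbornene is taken as 1-methylbicyclo[2.2.1]hept-2-ene; any 1-alkyl analogue should serve the same purpose.

## Route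

Step 1
Reactants: 1 (Z)-but-2-ene-1,4-diol
Product: 2 (2Z)-4-[(4-methoxyphenyl)methoxy]but-2-en-1-ol
Conditions: NaH (1.0 equiv), THF/DMF, 0 °C; then 4-methoxybenzyl chloride (1.0 equiv), 0 °C to rt; 1 used in threefold excess
Reagents that add atoms: 4-methoxybenzyl chloride, COc1ccc(CCl)cc1
Why: Williamson etherification of the mono-alkoxide; the excess of symmetrical diol keeps bis-alkylation low and the Z geometry is not touched.

Step 2
Reactants: 2 (2Z)-4-[(4-methoxyphenyl)methoxy]but-2-en-1-ol
Product: 3 [(2S,3R)-3-{[(4-methoxyphenyl)methoxy]methyl}oxiran-2-yl]methanol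
Conditions: Ti(OiPr)4 (10 mol%), L-(+)-diethyl tartrate (12 mol%), t-BuOOH (2 equiv), 4 Å molecular sieves, CH2Cl2, −20 °C
Reagents that add atoms: tert-butyl hydroperoxide, CC(C)(C)OO
Why: Katsuki–Sharpless epoxidation; the titanium–tartrate complex binds the allylic alcohol and the peroxide and delivers oxygen to one alkene face, the L-(+)-tartrate giving the 2S epoxy alcohol. Oxygen transfer is syn-stereospecific, so the Z-alkene gives the cis-epoxide and C3 is R.

Step 3
Reactants: 3 [(2S,3R)-3-{[(4-methoxyphenyl)methoxy]methyl}oxiran-2-yl]methanol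
Product: 4 (2R,3S)-4-[(4-methoxyphenyl)methoxy]-3-methylbutane-1,2-diol
Conditions: AlMe3 (3 equiv), CH2Cl2/hexane, 0 °C to rt; aqueous potassium sodium tartrate work-up
Reagents that add atoms: trimethylaluminium, C[Al](C)C
Why: Regioselective trialkylaluminium opening of a 2,3-epoxy alcohol to a 1,2-diol: the aluminium alkoxide at C1 holds a second AlMe3 on the epoxide oxygen and methyl is transferred to C3, remote from the alkoxide. The SN2 inversion at C3 sets C1' of the target as S; the C2–O bond (future O1–C2) is not broken.

Step 4
Reactants: 4 (2R,3S)-4-[(4-methoxyphenyl)methoxy]-3-methylbutane-1,2-diol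
Product: 6 (2R)-2-{(2S)-1-[(4-methoxyphenyl)methoxy]propan-2-yl}oxirane, via primary tosylate 5 (not isolated)
Conditions: TsCl (1.05 equiv), Et3N (1.5 equiv), Bu2SnO (2 mol%), CH2Cl2, 0 °C to rt; then K2CO3 (2 equiv), MeOH, rt
Reagents that add atoms: 4-toluenesulfonyl chloride, Cc1ccc(cc1)S(Cl)(=O)=O (its atoms stay in 5 only)
Why: Tin-acetal-catalysed sulfonylation selects the primary hydroxyl, and the secondary alkoxide then displaces the tosylate (intramolecular Williamson closure, 3-exo-tet). The oxygen on C2 is the nucleophile, so its configuration is retained.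

Step 5
Reactants: 7 4-iodobenzaldehyde
Product: 8 2-(4-iodophenyl)-1,3-dioxolane
Conditions: ethane-1,2-diol (3 equiv), TsOH·H2O (2 mol%), toluene, reflux, Dean–Stark trap
Reagents that add atoms: ethane-1,2-diol, OCCO
Why: Acid-catalysed acetalisation driven by azeotropic removal of water; the acetal shields the formyl group from the alkoxide and carbonate of step 6.

Step 6
Reactants: 8 2-(4-iodophenyl)-1,3-dioxolane; 6 (2R)-2-{(2S)-1-[(4-methoxyphenyl)methoxy]propan-2-yl}oxirane
Product: 9 2-[(2S)-2-{(2S)-1-[(4-methoxyphenyl)methoxy]propan-2-yl}-2,3-dihydro-1-benzofuran-5-yl]-1,3-dioxolane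
Conditions: Pd(OAc)2 (10 mol%), PPh3 (25 mol%), 1-methylbicyclo[2.2.1]hept-2-ene (1.0 equiv), Cs2CO3 (2.5 equiv), toluene, 100 °C; 8 (1.5 equiv), 6 (1.0 equiv)
Reagents that add atoms: none
Why: Zerovalent palladium inserts into the C–I bond of 8, the arylpalladium iodide adds across the norbornene from its exo face, and the metal then palladates the neighbouring aromatic C–H with carbonate as proton acceptor, giving a five-membered aryl–norbornyl palladacycle (divalent palladium). This metallacycle attacks the terminal CH2 of epoxide 6 in an SN2 sense, which raises the metal to the tetravalent state and frees the secondary alkoxide; aryl–alkyl reductive elimination then forms C3–C3a. β-Carbon elimination expels the norbornene, and the arylpalladium alkoxide closes the dihydrofuran ring by C–O reductive elimination from a six-membered oxapalladacycle, formally a 5-exo attack of the alkoxide on the ipso carbon (O1–C7a). The closest known reaction type is the palladium/norbornene (Catellani) annulation of ortho-substituted aryl iodides with terminal epoxides to 2,3-dihydrobenzofurans; for an iodide with two free ortho positions, bridgehead-substituted norbornenes are the established means of stopping after one ortho functionalisation, here combined with that annulation. No stereocentre is created: the C2–O bond of the epoxide is never broken and C1' is a spectator, so both centres of 6 pass into 9 unchanged (the descriptor at C2 changes from R to S only because the CIP ranking of its carbon neighbours changes). The step needs mono-alkylation, which the bridgehead methyl group should secure by making norbornene extrusion faster than a second C–H palladation, and attack at CH2 and not CH of the epoxide, which the branched C1' substituent secures sterically. The para acetal makes the two ortho positions equivalent, and the acetal and PMB ether are inert to carbonate at this temperature.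

Step 7
Reactants: 9 2-[(2S)-2-{(2S)-1-[(4-methoxyphenyl)methoxy]propan-2-yl}-2,3-dihydro-1-benzofuran-5-yl]-1,3-dioxolane
Product: 10 (2S)-2-{(2S)-1-[(4-methoxyphenyl)methoxy]propan-2-yl}-2,3-dihydro-1-benzofuran-5-carbaldehyde
Conditions: 1 M HCl, THF, rt
Reagents that add atoms: water, O
Why: Acid hydrolysis of an aryl dioxolane, fast here because the para ring oxygen stabilises the oxocarbenium ion; the PMB ether and the alkyl aryl ether survive dilute acid at room temperature.

Step 8
Reactants: 10 (2S)-2-{(2S)-1-[(4-methoxyphenyl)methoxy]propan-2-yl}-2,3-dihydro-1-benzofuran-5-carbaldehyde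
Product: 11 (2S)-2-[(2S)-1-hydroxypropan-2-yl]-2,3-dihydro-1-benzofuran-5-carbaldehyde
Conditions: DDQ (1.3 equiv), CH2Cl2/pH 7 phosphate buffer (10:1), 0 °C to rt
Reagents that add atoms: none
Why: Oxidative PMB cleavage by hydride abstraction at the electron-rich benzylic CH2 and hydrolysis of the oxocarbenium ion. The formyl group deactivates the dihydrobenzofuran, so dehydrogenation of the heterocycle should not compete.

Step 9
Reactants: 12 (2E)-3-(4-hydroxyphenyl)prop-2-enoic acid (p-coumaric acid)
Product: 14 (2E)-3-{4-[(tert-butyldimethylsilyl)oxy]phenyl}prop-2-enoic acid, via bis-silylated coumarate 13 (not isolated)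
Conditions: TBSCl (2.3 equiv), imidazole (4.6 equiv), DMF, rt; then AcOH/THF/H2O (3:1:1), rt
Reagents that add atoms: tert-butyldimethylsilyl chloride, CC(C)(C)[Si](C)(C)Cl
Why: Exhaustive silylation followed by selective hydrolysis of the silyl ester, which is far more labile than the aryl silyl ether; the alkene is not affected.

Step 10
Reactants: 11 (2S)-2-[(2S)-1-hydroxypropan-2-yl]-2,3-dihydro-1-benzofuran-5-carbaldehyde; 14 (2E)-3-{4-[(tert-butyldimethylsilyl)oxy]phenyl}prop-2-enoic acid
Product: 15 (2S)-2-[(2S)-5-formyl-2,3-dihydro-1-benzofuran-2-yl]propyl (2E)-3-{4-[(tert-butyldimethylsilyl)oxy]phenyl}prop-2-enoate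
Conditions: EDC·HCl (1.5 equiv), DMAP (0.2 equiv), CH2Cl2, 0 °C to rt; 14 (1.2 equiv)
Reagents that add atoms: none
Why: Steglich-type carbodiimide esterification of a primary alcohol; the aldehyde and the aryl silyl ether are inert and no stereocentre is involved.

Step 11
Reactants: 15 (2S)-2-[(2S)-5-formyl-2,3-dihydro-1-benzofuran-2-yl]propyl (2E)-3-{4-[(tert-butyldimethylsilyl)oxy]phenyl}prop-2-enoate
Product: 16 (2S)-2-[(2S)-5-formyl-2,3-dihydro-1-benzofuran-2-yl]propyl (2E)-3-(4-hydroxyphenyl)prop-2-enoate
Conditions: Bu4NF (1.1 equiv), AcOH (1.2 equiv), THF, 0 °C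
Reagents that add atoms: none
Why: Fluoride cleavage of an aryl silyl ether; acetic acid buffering keeps the medium from attacking the ester, and the aldehyde is non-enolisable. Desilylating here means the ammonium salts are removed from a neutral compound and not from the final acid.

Step 12
Reactants: 16 (2S)-2-[(2S)-5-formyl-2,3-dihydro-1-benzofuran-2-yl]propyl (2E)-3-(4-hydroxyphenyl)prop-2-enoate; 17 propanedioic acid (malonic acid)
Product: 18 (2E)-3-[(2S)-2-[(2S)-1-{[(2E)-3-(4-hydroxyphenyl)prop-2-enoyl]oxy}propan-2-yl]-2,3-dihydro-1-benzofuran-5-yl]prop-2-enoic acid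
Conditions: 17 (3 equiv), pyridine, piperidine (0.1 equiv), 80 °C; then 1 M HCl
Reagents that add atoms: none
Why: Knoevenagel–Doebner condensation: iminium-activated condensation followed by decarboxylative elimination should give the E-acrylic acid directly. Free phenols are routinely tolerated in this reaction, and the alkyl coumarate is a poor electrophile for pyridine or catalytic piperidine.

## Compound list

1 | (Z)-but-2-ene-1,4-diol | OC/C=C\CO | starting material
2 | (2Z)-4-[(4-methoxyphenyl)methoxy]but-2-en-1-ol | OC/C=C\COCc1ccc(OC)cc1 | intermediate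
3 | [(2S,3R)-3-{[(4-methoxyphenyl)methoxy]methyl}oxiran-2-yl]methanol | OC[C@@H]1O[C@@H]1COCc1ccc(OC)cc1 | intermediate
4 | (2R,3S)-4-[(4-methoxyphenyl)methoxy]-3-methylbutane-1,2-diol | OC[C@H](O)[C@@H](C)COCc1ccc(OC)cc1 | intermediate
5 | (2R,3S)-2-hydroxy-4-[(4-methoxyphenyl)methoxy]-3-methylbutyl 4-methylbenzenesulfonate | Cc1ccc(cc1)S(=O)(=O)OC[C@H](O)[C@@H](C)COCc1ccc(OC)cc1 | intermediate
6 | (2R)-2-{(2S)-1-[(4-methoxyphenyl)methoxy]propan-2-yl}oxirane | C[C@@H](COCc1ccc(OC)cc1)[C@@H]1CO1 | intermediate
7 | 4-iodobenzaldehyde | O=Cc1ccc(I)cc1 | starting material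
8 | 2-(4-iodophenyl)-1,3-dioxolane | Ic1ccc(cc1)C1OCCO1 | intermediate
9 | 2-[(2S)-2-{(2S)-1-[(4-methoxyphenyl)methoxy]propan-2-yl}-2,3-dihydro-1-benzofuran-5-yl]-1,3-dioxolane | C[C@@H](COCc1ccc(OC)cc1)[C@@H]1Cc2cc(C3OCCO3)ccc2O1 | intermediate
10 | (2S)-2-{(2S)-1-[(4-methoxyphenyl)methoxy]propan-2-yl}-2,3-dihydro-1-benzofuran-5-carbaldehyde | C[C@@H](COCc1ccc(OC)cc1)[C@@H]1Cc2cc(C=O)ccc2O1 | intermediate
11 | (2S)-2-[(2S)-1-hydroxypropan-2-yl]-2,3-dihydro-1-benzofuran-5-carbaldehyde | C[C@@H](CO)[C@@H]1Cc2cc(C=O)ccc2O1 | intermediate
12 | (2E)-3-(4-hydroxyphenyl)prop-2-enoic acid (p-coumaric acid) | OC(=O)/C=C/c1ccc(O)cc1 | starting material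
13 | tert-butyldimethylsilyl (2E)-3-{4-[(tert-butyldimethylsilyl)oxy]phenyl}prop-2-enoate | CC(C)(C)[Si](C)(C)OC(=O)/C=C/c1ccc(O[Si](C)(C)C(C)(C)C)cc1 | intermediate
14 | (2E)-3-{4-[(tert-butyldimethylsilyl)oxy]phenyl}prop-2-enoic acid | OC(=O)/C=C/c1ccc(O[Si](C)(C)C(C)(C)C)cc1 | intermediate
15 | (2S)-2-[(2S)-5-formyl-2,3-dihydro-1-benzofuran-2-yl]propyl (2E)-3-{4-[(tert-butyldimethylsilyl)oxy]phenyl}prop-2-enoate | C[C@@H](COC(=O)/C=C/c1ccc(O[Si](C)(C)C(C)(C)C)cc1)[C@@H]1Cc2cc(C=O)ccc2O1 | intermediate
16 | (2S)-2-[(2S)-5-formyl-2,3-dihydro-1-benzofuran-2-yl]propyl (2E)-3-(4-hydroxyphenyl)prop-2-enoate | C[C@@H](COC(=O)/C=C/c1ccc(O)cc1)[C@@H]1Cc2cc(C=O)ccc2O1 | intermediate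
17 | propanedioic acid (malonic acid) | OC(=O)CC(=O)O | starting material
18 | (2E)-3-[(2S)-2-[(2S)-1-{[(2E)-3-(4-hydroxyphenyl)prop-2-enoyl]oxy}propan-2-yl]-2,3-dihydro-1-benzofuran-5-yl]prop-2-enoic acid | C[C@@H](COC(=O)/C=C/c1ccc(O)cc1)[C@@H]1Cc2cc(/C=C/C(=O)O)ccc2O1 | target

## Step count and risks

Total step count: 12. Longest linear sequence: 10 steps (steps 1–4, 6–8 and 10–12, from 1).

**Step 6 (key step).** The most likely failure is a second ortho C–H palladation before the norbornene is extruded, which would alkylate both ortho positions and consume two equivalents of 6. Loss of the epoxide by iodide opening or isomerisation under hot carbonate is the second concern. The fallback builds the same two bonds one after the other; it sets out from 6 and comes back at 9.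
- Commercial 3-bromo-4-chlorobenzaldehyde F1 is acetalised to 2-(3-bromo-4-chlorophenyl)-1,3-dioxolane F2.
- Bromine–magnesium exchange with iPrMgCl·LiCl gives [2-chloro-5-(1,3-dioxolan-2-yl)phenyl]magnesium chloride F3.
- Under CuI catalysis F3 opens 6 at its CH2 to give (2S,3S)-1-[2-chloro-5-(1,3-dioxolan-2-yl)phenyl]-4-[(4-methoxyphenyl)methoxy]-3-methylbutan-2-ol F4.
- Palladium-catalysed intramolecular aryl etherification of F4 (Pd(OAc)2, a bulky di-tert-butyl(biaryl)phosphine, Cs2CO3, toluene, 80 °C) forms O1–C7a with retention at C2 and gives 9.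

**Step 3.** Methyl transfer may go partly to C2, because the ether oxygen on C4 removes the usual electronic preference for C3 and offers aluminium a second coordination site. The fallback changes the directing group; it sets out from 3 and comes back at 4.
- Oxidation of 3 (TEMPO, PhI(OAc)2, MeCN/H2O) gives (2R,3R)-3-{[(4-methoxyphenyl)methoxy]methyl}oxirane-2-carboxylic acid F5.
- Me2CuLi opens the carboxylate salt of F5 at C3, the carbon remote from the carboxylate, with inversion, giving (2R,3S)-2-hydroxy-4-[(4-methoxyphenyl)methoxy]-3-methylbutanoic acid F6.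
- LiAlH4 reduces F6 to 4.

**Step 2.** Z-allylic alcohols react slowly and with weaker enantiofacial control in titanium–tartrate epoxidation, so some of the wrong enantiomer could pass through to 6 and end as the inseparable enantiomer of 18. The fallback replaces asymmetric induction by resolution; it sets out from 2 and comes back at 6.
- 3-Chloroperbenzoic acid converts 2 into the racemate of 3 with [(2R,3S)-3-{[(4-methoxyphenyl)methoxy]methyl}oxiran-2-yl]methanol F7.
- Steps 3 and 4 on the racemate give 4 with (2S,3R)-4-[(4-methoxyphenyl)methoxy]-3-methylbutane-1,2-diol F8, then 5 with (2S,3R)-2-hydroxy-4-[(4-methoxyphenyl)methoxy]-3-methylbutyl 4-methylbenzenesulfonate F9, then 6 with (2S)-2-{(2R)-1-[(4-methoxyphenyl)methoxy]propan-2-yl}oxirane F10.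
- Jacobsen hydrolytic kinetic resolution with (R,R)-N,N'-bis(3,5-di-tert-butylsalicylidene)cyclohexane-1,2-diaminocobalt acetate (trivalent cobalt) and 0.55 equiv water is expected, by analogy with simple alkyl oxiranes, to hydrolyse F10 to F8 and leave 6. If the opposite sense is found, the (S,S) complex is used.
- The same resolution can be applied to enriched 6 from step 2 as a polishing step.

**Step 12.** Prolonged heating with amine may cause conjugate addition of piperidine, slow aminolysis of the coumarate ester, or incomplete decarboxylation. The fallback replaces condensation–decarboxylation by olefination with a masked carboxyl; it sets out from 16 and comes back at 18.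
- Wittig reaction of 16 with tert-butyl (triphenylphosphoranylidene)acetate (toluene, 40 °C) gives tert-butyl (2E)-3-[(2S)-2-[(2S)-1-{[(2E)-3-(4-hydroxyphenyl)prop-2-enoyl]oxy}propan-2-yl]-2,3-dihydro-1-benzofuran-5-yl]prop-2-enoate F11.
- Trifluoroacetic acid in CH2Cl2 with anisole as cation scavenger cleaves the tert-butyl ester of F11 to 18; the primary alkyl coumarate is stable to these conditions.

## Further compounds

F1 | step 6 | 3-bromo-4-chlorobenzaldehyde | O=Cc1ccc(Cl)c(Br)c1
F2 | step 6 | 2-(3-bromo-4-chlorophenyl)-1,3-dioxolane | Clc1ccc(cc1Br)C1OCCO1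
F3 | step 6 | [2-chloro-5-(1,3-dioxolan-2-yl)phenyl]magnesium chloride | Cl[Mg]c1cc(ccc1Cl)C1OCCO1
F4 | step 6 | (2S,3S)-1-[2-chloro-5-(1,3-dioxolan-2-yl)phenyl]-4-[(4-methoxyphenyl)methoxy]-3-methylbutan-2-ol | C[C@@H](COCc1ccc(OC)cc1)[C@@H](O)Cc1cc(ccc1Cl)C1OCCO1
F5 | step 3 | (2R,3R)-3-{[(4-methoxyphenyl)methoxy]methyl}oxirane-2-carboxylic acid | OC(=O)[C@@H]1O[C@@H]1COCc1ccc(OC)cc1
F6 | step 3 | (2R,3S)-2-hydroxy-4-[(4-methoxyphenyl)methoxy]-3-methylbutanoic acid | OC(=O)[C@H](O)[C@@H](C)COCc1ccc(OC)cc1
F7 | step 2 | [(2R,3S)-3-{[(4-methoxyphenyl)methoxy]methyl}oxiran-2-yl]methanol | OC[C@H]1O[C@H]1COCc1ccc(OC)cc1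
F8 | step 2 | (2S,3R)-4-[(4-methoxyphenyl)methoxy]-3-methylbutane-1,2-diol | OC[C@@H](O)[C@H](C)COCc1ccc(OC)cc1
F9 | step 2 | (2S,3R)-2-hydroxy-4-[(4-methoxyphenyl)methoxy]-3-methylbutyl 4-methylbenzenesulfonate | Cc1ccc(cc1)S(=O)(=O)OC[C@@H](O)[C@H](C)COCc1ccc(OC)cc1
F10 | step 2 | (2S)-2-{(2R)-1-[(4-methoxyphenyl)methoxy]propan-2-yl}oxirane | C[C@H](COCc1ccc(OC)cc1)[C@H]1CO1
F11 | step 12 | tert-butyl (2E)-3-[(2S)-2-[(2S)-1-{[(2E)-3-(4-hydroxyphenyl)prop-2-enoyl]oxy}propan-2-yl]-2,3-dihydro-1-benzofuran-5-yl]prop-2-enoate | C[C@@H](COC(=O)/C=C/c1ccc(O)cc1)[C@@H]1Cc2cc(/C=C/C(=O)OC(C)(C)C)ccc2O1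
A1 | alternative 1 | 4-bromo-2-iodophenol | Oc1ccc(Br)cc1I
A2 | alternative 1 | tert-butyldimethyl[(2-methylidenebut-3-en-1-yl)oxy]silane | C=CC(=C)CO[Si](C)(C)C(C)(C)C
A3 | alternative 1 | (2S)-5-bromo-2-{3-[(tert-butyldimethylsilyl)oxy]prop-1-en-2-yl}-2,3-dihydro-1-benzofuran | C=C(CO[Si](C)(C)C(C)(C)C)[C@@H]1Cc2cc(Br)ccc2O1
A4 | alternative 2 | 4-bromo-2-[(2E)-but-2-en-1-yl]phenol | C/C=C/Cc1cc(Br)ccc1O
A5 | alternative 2 | methyl (2R)-2-[(2S)-5-bromo-2,3-dihydro-1-benzofuran-2-yl]propanoate | C[C@@H](C(=O)OC)[C@@H]1Cc2cc(Br)ccc2O1
A6 | alternative 3 | N'-[(E)-(5-bromo-2-{[(2R)-3-[(tert-butyldimethylsilyl)oxy]-2-methylpropyl]oxy}phenyl)methylidene]-4-methylbenzenesulfonohydrazide | C[C@@H](CO[Si](C)(C)C(C)(C)C)COc1ccc(Br)cc1/C=N/NS(=O)(=O)c1ccc(C)cc1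
A7 | alternative 3 | (2S)-5-bromo-2-{(2S)-1-[(tert-butyldimethylsilyl)oxy]propan-2-yl}-2,3-dihydro-1-benzofuran | C[C@@H](CO[Si](C)(C)C(C)(C)C)[C@@H]1Cc2cc(Br)ccc2O1
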